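(Its constants stand for no real mixture.)

A charge here counts per litre of the first phase, while a concentration in a rate counts per litre of that species' own phase.

    substrate + reagent in the reaction phase → target (k1 = 0.250 M⁻¹ s⁻¹)
    reagent in the reaction phase ⇌ dormant form (K2 = 0.494, k2 = 0.215 s⁻¹)
    crystals ⇌ target, rate k3*(cs3 - [target]) while solid is left; crystals form when [target] > cs3 (cs3 = 17 mM, k3 = 0.399 s⁻¹)
    reagent in the reaction phase ⇌ reagent in the second phase, rate k4*([reagent in the reaction phase] - [reagent in the second phase]/K4) per volume of the first phase (K4 = 0.73, k4 = 0.0240 s⁻¹)
    reagent in the reaction phase + target → over-reacted product (k5 = 0.0442 M⁻¹ s⁻¹)

substrate 0.050 M; reagent in the second phase 0.200 M; time 1.5 min; volume of the second phase over the first 2.0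

- amounts and yields of target count crystals too
- in the second phase: reagent in the second phase; everything else is in the first
- charges count per volume of the first phase; a concentration in a rate is the amount of a species over the volume of its own phase; every rate counts per litre of the first phase
- given per volume of solution although it is solid: crystals
- run time (flask): 1.5 min

- beta: doubling the dissolution coefficient of step 3, all else as stated
- zeta: doubling the transfer coefficient of step 4, all else as stated
- theta: doubling the solubility in step 3, all else as stated
- gamma: doubling the amount of reagent in the second phase, all else as stated

* how much target and crystals together there is at 1.5 min, in percent of the substrate charged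
* concentration of target in solution at 50 s, in percent of saturation
* the change that raises the amount of target and crystals together at 1.5 min, in percent of the substrate charged most ("none" if none brings more than 2 percentage points) (beta / zeta / theta / gamma / none)
* amount of target and crystals together at 1.5 min, in percent of the substrate charged, after theta

- I reckoned 0.0677 M as the free-reagent level, the concentration of reagent in the reaction phase once its charge has shared itself among the reaction phase, the dormant form and the second phase with nothing reacting.
- Transfer fills the reaction phase with a time constant of 30.8 s, the transfer time, while the dormant form relaxes with a half-life of 1.07 s, far shorter, so I let the level rise with the transfer time.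
- Substrate, the limiting reagent, then decays pseudo-first-order under that rising level, leaving 35.7%. After a small over-reaction loss I committed to 60.7%. The level counts no reagent spent, and the substrate could take a quarter of the reagent charge, so I took that figure as high.
- Crystals need 34.0% of the substrate as target, and by hand dissolved target stood at 102% of saturation at 50 s.
- Beta: the half-life of dissolution is 1.74 s, far shorter than the transfer time, so I expected no visible change.
- Theta: the level stays put, and extra dissolved target meets step 5, which I reckoned would cost 1.6 percentage points.
- Zeta: the level stays and the transfer time shortens, leaving 28.3% of the substrate, a gain of 6.5 points.
- Gamma: the level doubles, leaving 12.7% of the substrate, a gain of 20 points, more than zeta.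
- The forecast gave 55% of target and crystals together at 1.5 min, lower than my yield, 93% of saturation at 50 s, gamma as the best change and 54.5% after theta, and held that “gamma wins and theta barely lowers the yield”.
- The flask gave 54.0% of target and crystals together at 1.5 min and 90.9% of saturation at 50 s.
- Beta brought 0.051 points, theta −0.73 points (to 53.3%), zeta 6.8 points and gamma 19 points, so gamma led.
- In the flask, reagent in the reaction phase read 0.0500 M at 1.50 min, which is 73.9% of the free-reagent level. The same level and transfer time, applied to the neighbouring flask stopped at 40 s, left 74.2% of the substrate by hand. That neighbour held 75.9% substrate, 23.5% target and 0% crystals, with reagent in the reaction phase at 0.0426 M, or 62.9% of the level.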